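## The problem

1. The target 28 (C60H42O30) is an achiral decamer of phloroglucinol: ten benzene rings joined by six diaryl ether bridges and three biaryl bonds, with 24 free phenols.
2. Lettering used throughout:
   - Ring A is the terminal 3,5-dihydroxyphenyl group on the oxygen at B1.
   - Ring B carries aryloxy groups at B1, B2 and B6 and OH at B4.
   - Ring C (OH at C2 and C6) is bound through C1–O to B2 and through C4–O to D1.
   - Ring D repeats ring B (aryloxy at D1, D2 and D6, OH at D4).
   - B6, D2 and D6 each carry the same 2,2',4,4',6,6'-hexahydroxybiphenyl-3-yloxy unit, made of an inner ring E (E1–O, OH at E2, E4 and E6, aryl at E5) and an outer ring F.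
3. There is no stereocentre, and each ring F is symmetric about its biaryl axis, so there is no chiral axis either; the whole difficulty lies in connectivity and crowding.
4. Every ether bridge joins two electron-rich rings and has two or three ortho oxygen substituents around it (B1 and D1 lie between two aryloxy groups, C1 and E1 between two oxygens). This is the worst case for Ullmann, Chan-Lam or SNAr chemistry on intact arenes, and ring B must also be desymmetrised, since B2 and B6 carry different aryloxy groups.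
5. The three biaryl bonds are tetra-ortho-oxygenated.
6. The free polyphenol is oxidised by air, above all in base, and is attacked by any electrophile, so all 24 hydroxyls must carry one protecting group that falls in a single neutral operation at the very end.
7. The feature that makes the key step possible: in rings B, C and D the oxygens stand at positions 1, 2, 6 and 4, and positions 3 and 5 are unsubstituted CH. Atoms 2–1–6 of each ring are therefore the O–C–C(O)–C–O chain of a 1,3-dioxygenated acetone, and atoms 3–4–5 are the CH–C(O)–CH chain of a 2-oxygenated malondialdehyde.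
8. If these three rings are built from their two C3 halves, every crowded aryl–O bond on B, C and D is first made as an O–CH2 bond by SN2 at an unhindered carbon next to a carbonyl group, and the ring is grown afterwards between the oxygens.

## Retrosynthesis

Abbreviation: HBB = 2,2',4,4',6,6'-hexakis(benzyloxy)biphenyl-3-yl, the benzylated ring E/ring F unit.

**28 from 27.** The 24 O–benzyl bonds are cut. Benzyl is preferred to methyl because hydrogenolysis is neutral. A 24-fold cleavage by a boron halide would expose phloroglucinol aryl ethers, which behave as enol ethers, to strong acid. The skeleton of 27 is no simpler, but 27 is a stable compound that can be chromatographed. The forward step must only leave diaryl ethers and biaryl bonds alone.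

**27 from 25 and 26.** The bond between O–B1 and ring A is cut. Ring A is the one ring with only 1,3,5-oxygens, so it does not fit the C3 + C3 analysis. It is also the one aryl partner with two free ortho positions, so a copper-catalysed coupling meets hindrance on the phenol side only. 25 is one ring smaller and 26 is bought. The forward reaction must arylate a phenol that lies between two aryloxy groups.

**25 from 23 and 11.**
- Ring B is cut through two C–C bonds, B2–B3 and B5–B6, and through none of its C–O bonds.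
- The neighbouring cuts at B2–O and B6–O would require two different hindered phenols to be coupled in turn to two equivalent positions of one arene. The C–C cut moves that choice to an open chain, where it is trivial.
- 23 is an acyclic ketone whose carbonyl oxygen becomes O–B1. 11 brings B3, B4 and B5 with O–B4 already benzylated. 25 therefore appears with exactly one free hydroxyl, the one needed next.
- The forward reaction must form two C–C bonds and aromatise in base without touching the electron-rich rings. Either CH2 group of 23 may react first, since both orders give the same ring.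

**23 from 21 and 22, and 22 from 6 and 7.** The O–CH2 bond between O–C1 and the future B2 is cut, then the O–CH2 bond between O–E1 and the future B6. The six-ring part 21 and the two-ring part 22 thus meet by SN2 at a primary carbon next to a carbonyl group. The same union at an aryl carbon would be the most hindered bond of the molecule, with three ortho substituents. The forward steps require monosubstitution of 7, secured by an excess of 7, and clean O-alkylation of 21.

**21 from 18 and 19.** Ring C is cut at C2–C3 and C5–C6. Here the large part sits on the electrophilic C3 half. The oxygen on the central carbon of 18 is O–D1 and becomes the C4–O–D1 bridge. The small ketone 19 delivers C2, C1 and C6 with both benzyl ethers in place and C1–OH free. The neighbouring cut at C4–O would need a ring C halide with its own synthesis, a temporary group on O–C1, and a copper coupling on the shielded phenol 13. The forward reaction is the same ring synthesis as for ring B.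

**18 from 13 and 14 by way of 15 and 16.** The O–CH2 bond at O–D1 is cut. The two-carbon unit of 14 is taken to the aldehyde 16 and extended by one carbon on its CH2 group. The trimethinium unit must be raised without electrophilic reagents, because a chloroiminium salt would formylate rings E and F. This dictates an amide acetal and an ammonium salt. Each precursor is simpler by one functional group. The forward steps require a partial ester reduction and an aminomethylenation.

**13 from 8 and 11 (key disconnection).**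
- Ring D is cut at D2–D3 and D5–D6.
- This single ring synthesis delivers the 1,2,3,5-tetraoxygenated ring, both tri-ortho-substituted bridges D2–O–E1 and D6–O–E1, the benzyl ether at D4 and the free hydroxyl at D1.
- The rival cuts at D2–O and D6–O leave a double coupling of a di-ortho-substituted phenol to an electron-rich dihaloarene.
- 8 is a symmetric ketone made in one SN2 step, so the precursor is much simpler than the product.
- The forward reaction must close a carbocycle rather than a pyran and must stop at a 1:1 condensation.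

**8 from 6 and 7, and 11 from 9.** Two O–CH2 bonds of 8 are cut, and both C3 reagents go back to bought compounds. The ortho benzyloxy groups of 6 matter little at a primary carbon next to a carbonyl group.

**6 from 1 by way of 2, 3 and 4.** The C–O bond at E1 is traced to a formyl group (aryl migration to oxygen), the formyl group to a C–H bond of 3, and the biaryl bond of 3 to two molecules of 2. The cut through the biaryl bond gives two identical halves, so no cross-selectivity is needed. All four aromatic C–H bonds of 3 are equivalent, so any monofunctionalisation gives the right isomer. One phenol, 6, then serves all three biphenyl units.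

## Roads not taken

**Alternative 1:** The most obvious plan cuts the aryl–O bonds at D2, D6, B2, B6 and C4 on intact benzene rings.
- *Forward key step:* a twofold CuI-catalysed Ullmann coupling of phenol 6 with 5-(benzyloxy)-1,3-dibromo-2-(methoxymethoxy)benzene A1. Acetal removal then gives 13, and the same pattern is repeated ring by ring.
- *Why the chosen plan is better:*
  - Each coupling would join a phenoxide with two ortho benzyloxy groups to an electron-rich bromide that has an ortho oxygen of its own. Both partners slow the copper cycle, while hydrodebromination and oxidation of the phenoxide go on at the high temperature needed.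
  - In ring B the two bromines are equivalent, so two different phenols could be brought in only statistically.
  - The central oxygen needs a group put on and taken off for each ring.
  - The largest fragments would meet in the most hindered coupling.
  - The chosen plan makes the same bridges by SN2 and needs no temporary group.

**Alternative 2:** The same C–O bonds are cut, but on a dearomatised ring.
- *Forward key step:* a twofold addition-elimination of the phenoxide of 6 on 2,6-dichloro-1,4-benzoquinone A2 to give 2,6-bis(HBB-oxy)-1,4-benzoquinone A3. Reduction and selective benzylation of the less hindered hydroxyl then give 13.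
- *Why the chosen plan is better:*
  - The free positions 3 and 5 of A2 are β to the carbonyl group at C1 and compete with the chlorinated carbons as acceptors. Addition there followed by loss of HCl shifts the substituent to the neighbouring carbon and opens the way to 2,5-patterns.
  - The phenoxide of 6 is a strong reductant and A2 an oxidant, so electron transfer competes.
  - Aryloxy groups on a quinone are leaving groups themselves, so a mixed ring B would scramble.
  - Two more steps are needed to reach 13. The chosen plan delivers O–D4 benzylated and O–D1 free directly.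

**Alternative 3:** D2–O and D6–O are cut on an aryne.
- *Forward key step:* a fluoride-triggered cascade of 5-(benzyloxy)-2-(trimethylsilyl)-1,3-phenylene bis(trifluoromethanesulfonate) A4.
  - The first aryne takes up the phenoxide of 6 at the carbon remote from the remaining triflate.
  - The aryl anion expels that triflate.
  - The second aryne, now flanked by an aryloxy group, takes up a second phenoxide at its remote carbon.
- *Why the chosen plan is better:*
  - The central carbon ends as C–H, in 1-(benzyloxy)-3,5-bis(HBB-oxy)benzene A5, so the oxygen at D1 is missing. It would have to be brought in by metalation, borylation and oxidation between two very large aryloxy groups, in the presence of thirteen benzyl ethers prone to Wittig rearrangement.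
  - Both additions happen in one flask, so ring B cannot be made unsymmetrical.
  - Two equivalents of the valuable phenol 6 face a reagent that also attacks electron-rich arenes.

Key step: step 7

Abbreviations in names: HBB as above; DAr = 4-(benzyloxy)-2,6-bis(HBB-oxy)phenyl (benzylated ring D unit); CAr = 2,6-bis(benzyloxy)-4-(DAr-oxy)phenyl (benzylated ring C–ring D unit).

Assumption: the C=C bonds of the push-pull compounds 10, 12, 17, 20 and 24 and of the cations of 11 and 18 isomerise easily, so no configuration is assigned to them; the target has no stereocentre and no stable chiral axis.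

## Steps

Step 1
Reactants: 1 1,3,5-tris(benzyloxy)benzene
Product: 2 1,3,5-tris(benzyloxy)-2-iodobenzene
Conditions: N-iodosuccinimide (1.0 equiv), MeCN, 0 °C to rt, dark
Reagents that add atoms: N-iodosuccinimide, O=C1CCC(=O)N1I
Why: Electrophilic aromatic iodination of a very electron-rich arene; the three free positions are equivalent and one equivalent of reagent should hold the reaction at the monoiodide.

Step 2
Reactants: 2 1,3,5-tris(benzyloxy)-2-iodobenzene (two molecules)
Product: 3 2,2',4,4',6,6'-hexakis(benzyloxy)-1,1'-biphenyl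
Conditions: Cu powder (activated, excess), DMF, 150 °C, under argon
Reagents that add atoms: none
Why: Classical Ullmann biaryl homocoupling, for which aryl iodides with two ortho alkoxy groups are standard substrates; both halves are identical, so no cross-selectivity is needed, and benzyl ethers tolerate the conditions.

Step 3
Reactants: 3 2,2',4,4',6,6'-hexakis(benzyloxy)-1,1'-biphenyl
Product: 4 2,2',4,4',6,6'-hexakis(benzyloxy)biphenyl-3-carbaldehyde
Conditions: POCl3 (1.05 equiv), DMF, 0 °C to rt; then H2O
Reagents that add atoms: N,N-dimethylformamide, CN(C)C=O; water, O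
Why: Vilsmeier-Haack formylation; the four aromatic C–H bonds of 3 are equivalent by symmetry, so any single attack gives 4. The formyl group deactivates its own ring and the limiting reagent protects the other ring; unreacted 3 can be recycled.

Step 4
Reactants: 4 2,2',4,4',6,6'-hexakis(benzyloxy)biphenyl-3-carbaldehyde
Product: 6 2,2',4,4',6,6'-hexakis(benzyloxy)biphenyl-3-ol (HBB-OH), via aryl formate 5 (not isolated)
Conditions: mCPBA (1.2 equiv), CH2Cl2, 0 °C to rt; then K2CO3 (cat.), MeOH/THF, rt, under argon
Reagents that add atoms: 3-chloroperoxybenzoic acid, OOC(=O)c1cccc(Cl)c1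
Why: Baeyer-Villiger oxidation with aryl migration, strongly favoured by the ortho and para alkoxy groups, gives formate 5, and methanolysis frees the phenol; this sets O–E1 between two benzyloxy groups without any aryl–O coupling.

Step 5
Reactants: 6 HBB-OH (2 equiv); 7 1,3-dichloropropan-2-one
Product: 8 1,3-bis(HBB-oxy)propan-2-one
Conditions: K2CO3 (2.5 equiv), acetone, rt to 50 °C, under argon
Reagents that add atoms: none
Why: Twofold Williamson ether synthesis on an α-chloroketone; the carbon attacked is primary and activated by the carbonyl group, so the two ortho benzyloxy groups of 6 should matter little.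

Step 6
Reactants: 9 2-(benzyloxy)acetaldehyde
Product: 11 N-[2-(benzyloxy)-3-(dimethylamino)prop-2-en-1-ylidene]-N-methylmethanaminium tetrafluoroborate, via enaminal 10 (not isolated)
Conditions: Me2NCH(OMe)2 (1.5 equiv), toluene, 60 °C; concentrate; Me2NH2BF4 (1.1 equiv), EtOH, rt to 50 °C
Reagents that add atoms: N,N-dimethylformamide dimethyl acetal, COC(OC)N(C)C; dimethylammonium tetrafluoroborate, C[NH2+]C.F[B-](F)(F)F
Why: Aminomethylenation of the activated CH2 group by the amide acetal gives the vinylogous formamide 10, and its condensation with a dimethylammonium salt is the standard way to a 2-substituted trimethinium salt.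

Step 7
Reactants: 8 1,3-bis(HBB-oxy)propan-2-one; 11 2-(benzyloxy)trimethinium tetrafluoroborate
Product: 13 4-(benzyloxy)-2,6-bis(HBB-oxy)phenol (DAr-OH), via aminodienone 12 (not isolated)
Conditions: KOtBu (2.5 equiv), THF, 0 °C; 11 (1.0 equiv), rt; then 60 °C; AcOH quench, under argon
Reagents that add atoms: none
Why: Proposed new method: the potassium enolate of 8 should add to one terminal carbon of the trimethinium cation of 11 and lose dimethylamine to give aminodienone 12 (bond D2–D3). Deprotonation of the second OCH2 group then gives a 1-oxidohexatriene, which closes ring D at D5–D6 by a thermal 6π electrocyclisation (formally a 6-endo-trig attack of the enolate carbon on the aminomethine carbon), and loss of the second dimethylamine leaves the phenoxide of 13. The closest known reaction type is the condensation of 1,3-disubstituted acetones such as dibenzyl ketone or acetonedicarboxylates with sodium nitromalonaldehyde or with 2-aryl and 2-halo trimethinium salts to 2,4,6-trisubstituted phenols; what has not been shown is the case in which all three substituents are oxygen. The benzyloxy group of 11 stands on the central carbon, a node of the LUMO of the cation, so it should leave the termini electrophilic, and each aryloxy group of 8 acidifies its CH2 group by induction. No stereocentre is formed, and the symmetry of 8 and 11 removes any question of regiochemistry. The step needs C- over O-closure, which is secured because closure through oxygen to a 2H-pyran is reversible and only the carbocycle can end as an aromatic anion. It needs 1:1 over 1:2 condensation, which is favoured by one equivalent of 11 and by warming only after 12 has formed. It also needs the electron-rich rings E and F to stay untouched, which the weak electrophilicity of 11 and the basic medium secure.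

Step 8
Reactants: 13 DAr-OH; 14 methyl bromoacetate
Product: 15 methyl 2-(DAr-oxy)acetate
Conditions: K2CO3 (2 equiv), DMF, rt to 40 °C, under argon
Reagents that add atoms: none
Why: Williamson ether synthesis; the shielded phenoxide O–D1 meets a small, activated primary bromide, so the future C4–O–D1 bridge is made at an sp3 carbon.

Step 9
Reactants: 15 methyl 2-(DAr-oxy)acetate
Product: 16 2-(DAr-oxy)acetaldehyde
Conditions: iBu2AlH (1.2 equiv), CH2Cl2/toluene, −78 °C; aqueous work-up
Reagents that add atoms: none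
Why: Partial reduction of an ester; the α-aryloxy group stabilises the tetrahedral aluminium hemiacetal at −78 °C, so the aldehyde should be set free only on work-up, and ethers are inert.

Step 10
Reactants: 16 2-(DAr-oxy)acetaldehyde
Product: 18 N-[2-(DAr-oxy)-3-(dimethylamino)prop-2-en-1-ylidene]-N-methylmethanaminium tetrafluoroborate, via enaminal 17 (not isolated)
Conditions: Me2NCH(OMe)2 (3 equiv), toluene, 60 °C; concentrate; Me2NH2BF4 (1.1 equiv), EtOH/CH2Cl2, rt to 40 °C
Reagents that add atoms: N,N-dimethylformamide dimethyl acetal, COC(OC)N(C)C; dimethylammonium tetrafluoroborate, C[NH2+]C.F[B-](F)(F)F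
Why: Same two operations as in step 6; neither reagent is an electrophile for arenes, whereas POCl3/DMF would formylate rings E and F.

Step 11
Reactants: 18 2-(DAr-oxy)trimethinium tetrafluoroborate; 19 1,3-bis(benzyloxy)propan-2-one
Product: 21 2,6-bis(benzyloxy)-4-(DAr-oxy)phenol (CAr-OH), via aminodienone 20 (not isolated)
Conditions: 19 (1.5 equiv), KOtBu (3 equiv), THF, 0 °C; 18, rt; then 60 °C; AcOH quench, under argon
Reagents that add atoms: none
Why: Proposed new method: same ring synthesis as in step 7 with the sizes exchanged, in which the enolate of the small ketone 19 attacks salt 18, the enolate of aminodienone 20 closes the C5–C6 bond by 6π electrocyclisation and dimethylamine is lost, so that ring C forms with C1–OH free, C2 and C6 benzylated and C4 already bound to O–D1. The closest known reaction type is the synthesis of phenols from 1,3-disubstituted acetones and 2-substituted trimethinium salts or malondialdehydes; a 2-aryloxy salt and a 1,3-dialkoxyacetone have not been shown as partners.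

Step 12
Reactants: 6 HBB-OH; 7 1,3-dichloropropan-2-one (5 equiv)
Product: 22 1-chloro-3-(HBB-oxy)propan-2-one
Conditions: K2CO3 (1.2 equiv), acetone, 0 °C to rt, slow addition of 6, under argon
Reagents that add atoms: none
Why: Williamson ether synthesis held at the first substitution by the excess of the cheap dichloride, which is removed afterwards.

Step 13
Reactants: 21 CAr-OH; 22 1-chloro-3-(HBB-oxy)propan-2-one
Product: 23 1-(CAr-oxy)-3-(HBB-oxy)propan-2-one
Conditions: K2CO3 (1.5 equiv), acetone, rt to 40 °C, under argon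
Reagents that add atoms: none
Why: Williamson ether synthesis on an α-chloroketone; the two large parts are joined at a primary carbon, and the difference between B2 and B6 is fixed here in the open chain.

Step 14
Reactants: 23 1-(CAr-oxy)-3-(HBB-oxy)propan-2-one; 11 2-(benzyloxy)trimethinium tetrafluoroborate
Product: 25 4-(benzyloxy)-2-(CAr-oxy)-6-(HBB-oxy)phenol, via aminodienone 24 (not isolated)
Conditions: KOtBu (2.5 equiv), THF, 0 °C; 11 (1.0 equiv), rt; then 60 °C; AcOH quench, under argon
Reagents that add atoms: none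
Why: Proposed new method: the ring synthesis of step 7 applied to the unsymmetrical ketone 23, by enolate addition to 11 with loss of dimethylamine, 6π electrocyclisation of the enolate of 24 and loss of the second dimethylamine; attack through either CH2 group leads to the same ring B, so no regiocontrol is needed. The closest known reaction type is the same as in step 7, phenols from 1,3-disubstituted acetones and 2-substituted trimethinium salts or nitromalonaldehyde.

Step 15
Reactants: 25 4-(benzyloxy)-2-(CAr-oxy)-6-(HBB-oxy)phenol; 26 1,3-bis(benzyloxy)-5-bromobenzene (3 equiv)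
Product: 27 tetracosa-O-benzyl ether of the target
Conditions: CuI (20 mol %), picolinic acid (40 mol %), K3PO4 (2 equiv), DMSO/toluene, 100 °C, under argon
Reagents that add atoms: none
Why: Ullmann-type diaryl ether synthesis with the CuI/picolinic acid system, which is suited to 2,6-disubstituted phenols; 26 has two free ortho positions and is used in excess, so hindrance lies on one side only.

Step 16
Reactants: 27 tetracosa-O-benzyl ether of the target
Product: 28 target CNP0294555.0
Conditions: H2 (1 to 4 bar), Pd(OH)2/C, THF/MeOH, rt; filtration and evaporation under argon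
Reagents that add atoms: none
Why: Hydrogenolysis of benzyl aryl ethers is neutral and leaves diaryl ethers and biaryl bonds untouched; all 24 hydroxyls are freed in one operation and the only by-product is volatile.

## Compound list

1 | 1,3,5-tris(benzyloxy)benzene | c1(OCc3ccccc3)cc(OCc3ccccc3)cc(OCc3ccccc3)c1 | starting material

2 | 1,3,5-tris(benzyloxy)-2-iodobenzene | Ic1c(OCc3ccccc3)cc(OCc3ccccc3)cc1OCc3ccccc3 | intermediate

3 | 2,2',4,4',6,6'-hexakis(benzyloxy)-1,1'-biphenyl | c1(OCc3ccccc3)cc(OCc3ccccc3)c(-c2c(OCc3ccccc3)cc(OCc3ccccc3)cc2OCc3ccccc3)c(OCc3ccccc3)c1 | intermediate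

4 | 2,2',4,4',6,6'-hexakis(benzyloxy)biphenyl-3-carbaldehyde | O=Cc1c(OCc3ccccc3)cc(OCc3ccccc3)c(-c2c(OCc3ccccc3)cc(OCc3ccccc3)cc2OCc3ccccc3)c1OCc3ccccc3 | intermediate

5 | 2,2',4,4',6,6'-hexakis(benzyloxy)biphenyl-3-yl formate | O=COc1c(OCc3ccccc3)cc(OCc3ccccc3)c(-c2c(OCc3ccccc3)cc(OCc3ccccc3)cc2OCc3ccccc3)c1OCc3ccccc3 | intermediate

6 | 2,2',4,4',6,6'-hexakis(benzyloxy)biphenyl-3-ol (HBB-OH) | Oc1c(OCc3ccccc3)cc(OCc3ccccc3)c(-c2c(OCc3ccccc3)cc(OCc3ccccc3)cc2OCc3ccccc3)c1OCc3ccccc3 | intermediate

7 | 1,3-dichloropropan-2-one | ClCC(=O)CCl | starting material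

8 | 1,3-bis(HBB-oxy)propan-2-one | O=C(COc1c(OCc3ccccc3)cc(OCc3ccccc3)c(-c2c(OCc3ccccc3)cc(OCc3ccccc3)cc2OCc3ccccc3)c1OCc3ccccc3)COc1c(OCc3ccccc3)cc(OCc3ccccc3)c(-c2c(OCc3ccccc3)cc(OCc3ccccc3)cc2OCc3ccccc3)c1OCc3ccccc3 | intermediate

9 | 2-(benzyloxy)acetaldehyde | O=CCOCc1ccccc1 | starting material

10 | 2-(benzyloxy)-3-(dimethylamino)prop-2-enal | CN(C)C=C(C=O)OCc1ccccc1 | intermediate

11 | N-[2-(benzyloxy)-3-(dimethylamino)prop-2-en-1-ylidene]-N-methylmethanaminium tetrafluoroborate | CN(C)C=C(C=[N+](C)C)OCc1ccccc1.F[B-](F)(F)F | intermediate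

12 | 5-(benzyloxy)-6-(dimethylamino)-1,3-bis(HBB-oxy)hexa-3,5-dien-2-one | CN(C)C=C(OCc3ccccc3)C=C(Oc1c(OCc3ccccc3)cc(OCc3ccccc3)c(-c2c(OCc3ccccc3)cc(OCc3ccccc3)cc2OCc3ccccc3)c1OCc3ccccc3)C(=O)COc1c(OCc3ccccc3)cc(OCc3ccccc3)c(-c2c(OCc3ccccc3)cc(OCc3ccccc3)cc2OCc3ccccc3)c1OCc3ccccc3 | intermediate

13 | 4-(benzyloxy)-2,6-bis(HBB-oxy)phenol (DAr-OH) | Oc4c(Oc1c(OCc3ccccc3)cc(OCc3ccccc3)c(-c2c(OCc3ccccc3)cc(OCc3ccccc3)cc2OCc3ccccc3)c1OCc3ccccc3)cc(OCc3ccccc3)cc4Oc1c(OCc3ccccc3)cc(OCc3ccccc3)c(-c2c(OCc3ccccc3)cc(OCc3ccccc3)cc2OCc3ccccc3)c1OCc3ccccc3 | intermediate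

14 | methyl bromoacetate | COC(=O)CBr | starting material

15 | methyl 2-(DAr-oxy)acetate | COC(=O)COc4c(Oc1c(OCc3ccccc3)cc(OCc3ccccc3)c(-c2c(OCc3ccccc3)cc(OCc3ccccc3)cc2OCc3ccccc3)c1OCc3ccccc3)cc(OCc3ccccc3)cc4Oc1c(OCc3ccccc3)cc(OCc3ccccc3)c(-c2c(OCc3ccccc3)cc(OCc3ccccc3)cc2OCc3ccccc3)c1OCc3ccccc3 | intermediate

16 | 2-(DAr-oxy)acetaldehyde | O=CCOc4c(Oc1c(OCc3ccccc3)cc(OCc3ccccc3)c(-c2c(OCc3ccccc3)cc(OCc3ccccc3)cc2OCc3ccccc3)c1OCc3ccccc3)cc(OCc3ccccc3)cc4Oc1c(OCc3ccccc3)cc(OCc3ccccc3)c(-c2c(OCc3ccccc3)cc(OCc3ccccc3)cc2OCc3ccccc3)c1OCc3ccccc3 | intermediate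

17 | 2-(DAr-oxy)-3-(dimethylamino)prop-2-enal | CN(C)C=C(C=O)Oc4c(Oc1c(OCc3ccccc3)cc(OCc3ccccc3)c(-c2c(OCc3ccccc3)cc(OCc3ccccc3)cc2OCc3ccccc3)c1OCc3ccccc3)cc(OCc3ccccc3)cc4Oc1c(OCc3ccccc3)cc(OCc3ccccc3)c(-c2c(OCc3ccccc3)cc(OCc3ccccc3)cc2OCc3ccccc3)c1OCc3ccccc3 | intermediate

18 | N-[2-(DAr-oxy)-3-(dimethylamino)prop-2-en-1-ylidene]-N-methylmethanaminium tetrafluoroborate | CN(C)C=C(C=[N+](C)C)Oc4c(Oc1c(OCc3ccccc3)cc(OCc3ccccc3)c(-c2c(OCc3ccccc3)cc(OCc3ccccc3)cc2OCc3ccccc3)c1OCc3ccccc3)cc(OCc3ccccc3)cc4Oc1c(OCc3ccccc3)cc(OCc3ccccc3)c(-c2c(OCc3ccccc3)cc(OCc3ccccc3)cc2OCc3ccccc3)c1OCc3ccccc3.F[B-](F)(F)F | intermediate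

19 | 1,3-bis(benzyloxy)propan-2-one | O=C(COCc1ccccc1)COCc1ccccc1 | starting material

20 | 1,3-bis(benzyloxy)-5-(DAr-oxy)-6-(dimethylamino)hexa-3,5-dien-2-one | CN(C)C=C(Oc4c(Oc1c(OCc3ccccc3)cc(OCc3ccccc3)c(-c2c(OCc3ccccc3)cc(OCc3ccccc3)cc2OCc3ccccc3)c1OCc3ccccc3)cc(OCc3ccccc3)cc4Oc1c(OCc3ccccc3)cc(OCc3ccccc3)c(-c2c(OCc3ccccc3)cc(OCc3ccccc3)cc2OCc3ccccc3)c1OCc3ccccc3)C=C(OCc3ccccc3)C(=O)COCc3ccccc3 | intermediate

21 | 2,6-bis(benzyloxy)-4-(DAr-oxy)phenol (CAr-OH) | Oc5c(OCc3ccccc3)cc(Oc4c(Oc1c(OCc3ccccc3)cc(OCc3ccccc3)c(-c2c(OCc3ccccc3)cc(OCc3ccccc3)cc2OCc3ccccc3)c1OCc3ccccc3)cc(OCc3ccccc3)cc4Oc1c(OCc3ccccc3)cc(OCc3ccccc3)c(-c2c(OCc3ccccc3)cc(OCc3ccccc3)cc2OCc3ccccc3)c1OCc3ccccc3)cc5OCc3ccccc3 | intermediate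

22 | 1-chloro-3-(HBB-oxy)propan-2-one | ClCC(=O)COc1c(OCc3ccccc3)cc(OCc3ccccc3)c(-c2c(OCc3ccccc3)cc(OCc3ccccc3)cc2OCc3ccccc3)c1OCc3ccccc3 | intermediate

23 | 1-(CAr-oxy)-3-(HBB-oxy)propan-2-one | O=C(COc1c(OCc3ccccc3)cc(OCc3ccccc3)c(-c2c(OCc3ccccc3)cc(OCc3ccccc3)cc2OCc3ccccc3)c1OCc3ccccc3)COc5c(OCc3ccccc3)cc(Oc4c(Oc1c(OCc3ccccc3)cc(OCc3ccccc3)c(-c2c(OCc3ccccc3)cc(OCc3ccccc3)cc2OCc3ccccc3)c1OCc3ccccc3)cc(OCc3ccccc3)cc4Oc1c(OCc3ccccc3)cc(OCc3ccccc3)c(-c2c(OCc3ccccc3)cc(OCc3ccccc3)cc2OCc3ccccc3)c1OCc3ccccc3)cc5OCc3ccccc3 | intermediate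

24 | 5-(benzyloxy)-1-(CAr-oxy)-6-(dimethylamino)-3-(HBB-oxy)hexa-3,5-dien-2-one | CN(C)C=C(OCc3ccccc3)C=C(Oc1c(OCc3ccccc3)cc(OCc3ccccc3)c(-c2c(OCc3ccccc3)cc(OCc3ccccc3)cc2OCc3ccccc3)c1OCc3ccccc3)C(=O)COc5c(OCc3ccccc3)cc(Oc4c(Oc1c(OCc3ccccc3)cc(OCc3ccccc3)c(-c2c(OCc3ccccc3)cc(OCc3ccccc3)cc2OCc3ccccc3)c1OCc3ccccc3)cc(OCc3ccccc3)cc4Oc1c(OCc3ccccc3)cc(OCc3ccccc3)c(-c2c(OCc3ccccc3)cc(OCc3ccccc3)cc2OCc3ccccc3)c1OCc3ccccc3)cc5OCc3ccccc3 | intermediate

25 | 4-(benzyloxy)-2-(CAr-oxy)-6-(HBB-oxy)phenol | Oc6c(Oc1c(OCc3ccccc3)cc(OCc3ccccc3)c(-c2c(OCc3ccccc3)cc(OCc3ccccc3)cc2OCc3ccccc3)c1OCc3ccccc3)cc(OCc3ccccc3)cc6Oc5c(OCc3ccccc3)cc(Oc4c(Oc1c(OCc3ccccc3)cc(OCc3ccccc3)c(-c2c(OCc3ccccc3)cc(OCc3ccccc3)cc2OCc3ccccc3)c1OCc3ccccc3)cc(OCc3ccccc3)cc4Oc1c(OCc3ccccc3)cc(OCc3ccccc3)c(-c2c(OCc3ccccc3)cc(OCc3ccccc3)cc2OCc3ccccc3)c1OCc3ccccc3)cc5OCc3ccccc3 | intermediate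

26 | 1,3-bis(benzyloxy)-5-bromobenzene | Brc1cc(OCc2ccccc2)cc(OCc2ccccc2)c1 | starting material

27 | tetracosa-O-benzyl ether of the target (3,5-bis(benzyloxy)phenyl ether of 25) | c7(OCc3ccccc3)cc(OCc3ccccc3)cc(Oc6c(Oc1c(OCc3ccccc3)cc(OCc3ccccc3)c(-c2c(OCc3ccccc3)cc(OCc3ccccc3)cc2OCc3ccccc3)c1OCc3ccccc3)cc(OCc3ccccc3)cc6Oc5c(OCc3ccccc3)cc(Oc4c(Oc1c(OCc3ccccc3)cc(OCc3ccccc3)c(-c2c(OCc3ccccc3)cc(OCc3ccccc3)cc2OCc3ccccc3)c1OCc3ccccc3)cc(OCc3ccccc3)cc4Oc1c(OCc3ccccc3)cc(OCc3ccccc3)c(-c2c(OCc3ccccc3)cc(OCc3ccccc3)cc2OCc3ccccc3)c1OCc3ccccc3)cc5OCc3ccccc3)c7 | intermediate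

28 | CNP0294555.0 | Oc1cc(O)cc(Oc2c(Oc3c(O)cc(Oc4c(Oc5c(O)cc(O)c(-c6c(O)cc(O)cc6O)c5O)cc(O)cc4Oc4c(O)cc(O)c(-c5c(O)cc(O)cc5O)c4O)cc3O)cc(O)cc2Oc2c(O)cc(O)c(-c3c(O)cc(O)cc3O)c2O)c1 | target

## Step count and least certain steps

Total step count: 16.

Longest linear sequence: 14 steps (1, 2, 3, 4, 5, 7, 8, 9, 10, 11, 13, 14, 15, 16).

**Step 7 (key step).**
- *Risk:* The most likely failure is stalling at the open-chain stage. The aminodienone forms in an extended geometry, and closure needs rotation about its central double bond into a crowded coiled conformer between two very large aryloxy groups. The first C–C bond may also form slowly at the shielded enolate carbon, and a second condensation at the other CH2 group can compete.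
- *Fallback:* It sets out from 6 and comes back at 13.
  - Commercial 2,6-difluoro-4-hydroxybenzaldehyde is benzylated to 4-(benzyloxy)-2,6-difluorobenzaldehyde F1.
  - Both fluorines, ortho to the formyl group, are displaced by the phenoxide of 6 in an SNAr reaction (K2CO3, DMSO, 110 °C) to give 4-(benzyloxy)-2,6-bis(HBB-oxy)benzaldehyde F2.
  - Baeyer-Villiger oxidation with mCPBA gives 4-(benzyloxy)-2,6-bis(HBB-oxy)phenyl formate F3, and methanolysis gives 13.

**Step 11.**
- *Risk:* The large partner is the electrophile here. The bulky aryloxy group on the central carbon may twist the cation out of plane and shield both termini, so that self-aldol condensation of the small ketone overtakes the wanted addition.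
- *Fallback:* It sets out from 13 and comes back at 21.
  - Commercial 5-bromobenzene-1,2,3-triol is allylated at its central, most acidic hydroxyl (allyl bromide, Li2CO3, DMF) to 2-(allyloxy)-5-bromobenzene-1,3-diol F4.
  - F4 is benzylated to 2-(allyloxy)-1,3-bis(benzyloxy)-5-bromobenzene F5.
  - Ullmann coupling of 13 with F5 (CuI, picolinic acid, K3PO4) gives 2-(allyloxy)-1,3-bis(benzyloxy)-5-(DAr-oxy)benzene F6.
  - Deallylation with Pd(PPh3)4 and morpholine gives 21.

**Step 14.**
- *Risk:* The same stalling before ring closure is possible, now on the most valuable substrate. Poor solubility of the large potassium enolate and slow attack at both shielded CH2 groups add to it, leaving time for base-induced condensation of the ketone with itself.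
- *Fallback:* It sets out from 6 and 21 and comes back at 25.
  - One fluorine of F1 is displaced by the phenoxide of 6 (one equivalent) to give 4-(benzyloxy)-2-fluoro-6-(HBB-oxy)benzaldehyde F7.
  - The second fluorine is displaced by the phenoxide of 21 to give 4-(benzyloxy)-2-(CAr-oxy)-6-(HBB-oxy)benzaldehyde F8.
  - Baeyer-Villiger oxidation gives 4-(benzyloxy)-2-(CAr-oxy)-6-(HBB-oxy)phenyl formate F9, and methanolysis gives 25.

**Step 15.**
- *Risk:* The phenoxide lies between two very large aryloxy groups, so its binding to copper and the C–O bond formation may be slow. Hydrodebromination of the bromide and oxidation of the electron-rich phenoxide then take over.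
- *Fallback:* It sets out from 25 and comes back at 27.
  - 3,5-bis(benzyloxy)-2-(trimethylsilyl)phenyl trifluoromethanesulfonate F10, made in three routine operations from commercial 3,5-bis(benzyloxy)phenol, is treated with CsF in MeCN/toluene in the presence of 25.
  - The 3,5-bis(benzyloxy)benzyne F11 so formed is attacked by the phenoxide at the aryne carbon remote from the neighbouring benzyloxy group. This places the negative charge next to that oxygen and gives the 1,3,5-pattern of ring A. Protonation gives 27.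

**Step 16.**
- *Risk:* Debenzylation may stay incomplete, because partly deprotected intermediates change solubility and adsorb on the catalyst. Air oxidation during isolation of the free polyphenol is the second risk.
- *Fallback:* It sets out from 27 and comes back at 28.
  - The crude hydrogenolysis product is acetylated at once (Ac2O, pyridine) to the tetracosaacetate of the target F12, which is stable and can be purified by chromatography.
  - F12 is deacetylated under argon with catalytic NaOMe in MeOH (Zemplén conditions) to 28.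

## Further compounds

F1 | step 7 | 4-(benzyloxy)-2,6-difluorobenzaldehyde | O=Cc1c(F)cc(OCc2ccccc2)cc1F

F2 | step 7 | 4-(benzyloxy)-2,6-bis(HBB-oxy)benzaldehyde | O=Cc4c(Oc1c(OCc3ccccc3)cc(OCc3ccccc3)c(-c2c(OCc3ccccc3)cc(OCc3ccccc3)cc2OCc3ccccc3)c1OCc3ccccc3)cc(OCc3ccccc3)cc4Oc1c(OCc3ccccc3)cc(OCc3ccccc3)c(-c2c(OCc3ccccc3)cc(OCc3ccccc3)cc2OCc3ccccc3)c1OCc3ccccc3

F3 | step 7 | 4-(benzyloxy)-2,6-bis(HBB-oxy)phenyl formate | O=COc4c(Oc1c(OCc3ccccc3)cc(OCc3ccccc3)c(-c2c(OCc3ccccc3)cc(OCc3ccccc3)cc2OCc3ccccc3)c1OCc3ccccc3)cc(OCc3ccccc3)cc4Oc1c(OCc3ccccc3)cc(OCc3ccccc3)c(-c2c(OCc3ccccc3)cc(OCc3ccccc3)cc2OCc3ccccc3)c1OCc3ccccc3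

F4 | step 11 | 2-(allyloxy)-5-bromobenzene-1,3-diol | C=CCOc1c(O)cc(Br)cc1O

F5 | step 11 | 2-(allyloxy)-1,3-bis(benzyloxy)-5-bromobenzene | C=CCOc1c(OCc2ccccc2)cc(Br)cc1OCc2ccccc2

F6 | step 11 | 2-(allyloxy)-1,3-bis(benzyloxy)-5-(DAr-oxy)benzene | C=CCOc5c(OCc3ccccc3)cc(Oc4c(Oc1c(OCc3ccccc3)cc(OCc3ccccc3)c(-c2c(OCc3ccccc3)cc(OCc3ccccc3)cc2OCc3ccccc3)c1OCc3ccccc3)cc(OCc3ccccc3)cc4Oc1c(OCc3ccccc3)cc(OCc3ccccc3)c(-c2c(OCc3ccccc3)cc(OCc3ccccc3)cc2OCc3ccccc3)c1OCc3ccccc3)cc5OCc3ccccc3

F7 | step 14 | 4-(benzyloxy)-2-fluoro-6-(HBB-oxy)benzaldehyde | O=Cc6c(F)cc(OCc3ccccc3)cc6Oc1c(OCc3ccccc3)cc(OCc3ccccc3)c(-c2c(OCc3ccccc3)cc(OCc3ccccc3)cc2OCc3ccccc3)c1OCc3ccccc3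

F8 | step 14 | 4-(benzyloxy)-2-(CAr-oxy)-6-(HBB-oxy)benzaldehyde | O=Cc6c(Oc1c(OCc3ccccc3)cc(OCc3ccccc3)c(-c2c(OCc3ccccc3)cc(OCc3ccccc3)cc2OCc3ccccc3)c1OCc3ccccc3)cc(OCc3ccccc3)cc6Oc5c(OCc3ccccc3)cc(Oc4c(Oc1c(OCc3ccccc3)cc(OCc3ccccc3)c(-c2c(OCc3ccccc3)cc(OCc3ccccc3)cc2OCc3ccccc3)c1OCc3ccccc3)cc(OCc3ccccc3)cc4Oc1c(OCc3ccccc3)cc(OCc3ccccc3)c(-c2c(OCc3ccccc3)cc(OCc3ccccc3)cc2OCc3ccccc3)c1OCc3ccccc3)cc5OCc3ccccc3

F9 | step 14 | 4-(benzyloxy)-2-(CAr-oxy)-6-(HBB-oxy)phenyl formate | O=COc6c(Oc1c(OCc3ccccc3)cc(OCc3ccccc3)c(-c2c(OCc3ccccc3)cc(OCc3ccccc3)cc2OCc3ccccc3)c1OCc3ccccc3)cc(OCc3ccccc3)cc6Oc5c(OCc3ccccc3)cc(Oc4c(Oc1c(OCc3ccccc3)cc(OCc3ccccc3)c(-c2c(OCc3ccccc3)cc(OCc3ccccc3)cc2OCc3ccccc3)c1OCc3ccccc3)cc(OCc3ccccc3)cc4Oc1c(OCc3ccccc3)cc(OCc3ccccc3)c(-c2c(OCc3ccccc3)cc(OCc3ccccc3)cc2OCc3ccccc3)c1OCc3ccccc3)cc5OCc3ccccc3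

F10 | step 15 | 3,5-bis(benzyloxy)-2-(trimethylsilyl)phenyl trifluoromethanesulfonate | C[Si](C)(C)c1c(OCc2ccccc2)cc(OCc2ccccc2)cc1OS(=O)(=O)C(F)(F)F

F11 | step 15 | 3,5-bis(benzyloxy)benzyne | C1#CC(OCc2ccccc2)=CC(OCc2ccccc2)=C1

F12 | step 16 | tetracosaacetate of the target | CC(=O)Oc1cc(OC(C)=O)cc(Oc2c(Oc3c(OC(C)=O)cc(Oc4c(Oc5c(OC(C)=O)cc(OC(C)=O)c(-c6c(OC(C)=O)cc(OC(C)=O)cc6OC(C)=O)c5OC(C)=O)cc(OC(C)=O)cc4Oc4c(OC(C)=O)cc(OC(C)=O)c(-c5c(OC(C)=O)cc(OC(C)=O)cc5OC(C)=O)c4OC(C)=O)cc3OC(C)=O)cc(OC(C)=O)cc2Oc2c(OC(C)=O)cc(OC(C)=O)c(-c3c(OC(C)=O)cc(OC(C)=O)cc3OC(C)=O)c2OC(C)=O)c1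

A1 | alternative 1 | 5-(benzyloxy)-1,3-dibromo-2-(methoxymethoxy)benzene | COCOc1c(Br)cc(OCc2ccccc2)cc1Br

A2 | alternative 2 | 2,6-dichloro-1,4-benzoquinone | O=C1C=C(Cl)C(=O)C(Cl)=C1

A3 | alternative 2 | 2,6-bis(HBB-oxy)-1,4-benzoquinone | O=C4C=C(Oc1c(OCc3ccccc3)cc(OCc3ccccc3)c(-c2c(OCc3ccccc3)cc(OCc3ccccc3)cc2OCc3ccccc3)c1OCc3ccccc3)C(=O)C(Oc1c(OCc3ccccc3)cc(OCc3ccccc3)c(-c2c(OCc3ccccc3)cc(OCc3ccccc3)cc2OCc3ccccc3)c1OCc3ccccc3)=C4

A4 | alternative 3 | 5-(benzyloxy)-2-(trimethylsilyl)-1,3-phenylene bis(trifluoromethanesulfonate) | C[Si](C)(C)c1c(OS(=O)(=O)C(F)(F)F)cc(OCc2ccccc2)cc1OS(=O)(=O)C(F)(F)F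

A5 | alternative 3 | 1-(benzyloxy)-3,5-bis(HBB-oxy)benzene | c4(Oc1c(OCc3ccccc3)cc(OCc3ccccc3)c(-c2c(OCc3ccccc3)cc(OCc3ccccc3)cc2OCc3ccccc3)c1OCc3ccccc3)cc(OCc3ccccc3)cc(Oc1c(OCc3ccccc3)cc(OCc3ccccc3)c(-c2c(OCc3ccccc3)cc(OCc3ccccc3)cc2OCc3ccccc3)c1OCc3ccccc3)c4
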